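The constants used here were chosen freely; the result is computed.

How much G.X stands in this flask at the end of the run, and which change adds most to it?

    X ⇌ Q, rate k1*([X] - [Q]/K1) per volume of the first phase (K1 = 1.3, k1 = 0.037 min⁻¹)
    G + G.X → G.G.X (k2 = 1.5 M⁻¹ min⁻¹)
    G + X → G.X (k3 = 3.3 M⁻¹ min⁻¹)

G 0.20 M; Q 1.10 equiv; time 6.0 min; volume of the second phase over the first 0.50

- south: doubling the amount of Q, all else as stated
- north-east: doubling the transfer coefficient of step 1, all else as stated

- in percentages every species weighs as the G in it: one G.G.X counts as two
- in the second phase: Q; everything else is in the first
- charges count per volume of the first phase; a concentration in a rate is the amount of a species over the volume of its own phase; every rate counts per litre of the first phase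
- run time (flask): 6.0 min

1. G.X at 6.0 min, in percent of the G charged
2. the change that raises the amount of G.X at 6.0 min, in percent of the G charged most ("none" if none brings more than 2 percentage points) (south / north-east / none)
3. amount of G.X at 6.0 min, in percent of the G charged, after south

To whoever takes over: the flask was charged with G in the first phase and Q in the second, at 0.440 M there, and Q crosses over to become the X that meets G. I reckon from that feed of X, 0.0125 M min⁻¹ at the start. Note that G.X is lost to G, not to X. With G held at its charge, X has a pseudo-first-order loss x of 0.660 min⁻¹ and G.X a loss p of 0.300 min⁻¹.

I call the balance share the part of the charged G standing as G.X when the starting feed equals the loss of G.X, with G held at its charge: 20.9 %.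

After time t, this chain has climbed a fraction of one minus (x·e^(−pt) − p·e^(−xt))/(x − p), here 0.713. Q also drains, at 0.0569 min⁻¹, so the average feed is 0.847 of the first. Holding G is rough, since the feed brings in X equal to about a third of the G charged.

The product of the three gives 12.6 % G.X when you come. Doubling Q doubles the balance share and leaves the drain: 25.2 %. Doubling the transfer coefficient doubles the balance share and the drain, giving 21.6 %, less than with Q. So my choice is south.

The forecast says 13 %, south and 25 %, since “doubling Q keeps that feed up for the whole run instead of draining Q faster”.

The flask gives 12.5 %, and after south 24.8 %. South gains 12 percentage points against 8.5 points for north-east, so the choice is south.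

The neighbouring flask, read at 1.5 min, takes the same reckoning with its own time. Its balance share stays 20.9 %, its climb is 0.141 and its average feed is 0.958 of the first, which makes 2.81 %. That neighbouring flask holds G.X at 2.77 %.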